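A direct plan would close ring C first: 2′,6′-dihydroxy-4′-methoxyacetophenone A1 would give, with DMF dimethyl acetal and then acid, 5-hydroxy-7-methoxychromone A2, whose chloromagnesium phenoxide would be zincated at C2 with TMPZnCl·LiCl to the C2-zinc reagent A3 and then coupled with 5-iodo-1,2,3-trimethoxybenzene A4 under zerovalent palladium catalysis. Its weakest operations would be:
- the C2 zincation of A2 beside a metalated peri-hydroxyl: it has no precedent, C2 versus C3 would hang on an untested chelate, and the metalated ring could open to an ynone phenoxide;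
- the Negishi coupling of the doubly metalated A3 with A4: the only convergent bond would be made last, with all material at stake;
- the early closure of A1 to chromone A2: it would leave C2 bare and force the aryl group onto a C–H bond.

**Plan of the new route**
The retrosynthesis cuts O1–C2 and then, together, C4–C4a and O1–C8a. Ring A is delivered as 3,5-dimethoxybenzyne; C2–C3–C4 and ring B come as an arylpropiolic acid. Ring C arises last, in one operation in which the aryne takes up O1 and C4 on neighbouring carbons.
The feature used: in ring A the ether oxygen (on C8a) and the carbonyl carbon (on C4a) are ortho to each other, and C4a is flanked by the oxygenated C5. An alkoxy group on C5 beside the triple bond C4a≡C8a sends the carboxylate oxygen to C8a and leaves the carbanion on C4a for the acyl shift.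
The C2–aryl bond is present from the start in the alkyne, nothing is metalated at C2 or C3, and no chromone exists before the key step. The 5-OH is freed last by cleaving the one methyl ether peri to the carbonyl.

Key step: step 4

Remark: 3,5-dimethoxyphenol and 5-ethynyl-1,2,3-trimethoxybenzene are taken as purchasable; the target has no stereocentre, so no configuration has to be set.

Step 1
Reactants: 1 3,5-dimethoxyphenol
Product: 2 2-bromo-3,5-dimethoxyphenol
Conditions: NBS (1.0 equiv), CH2Cl2, −78 °C → rt, dark
Reagents that add atoms: N-bromosuccinimide, O=C1CCC(=O)N1Br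
Why: Electrophilic aromatic bromination of an electron-rich phenol should go to one of the two equivalent positions ortho to OH (each also para to a methoxy group) rather than to C4, which is flanked by two methoxy groups, and one equivalent of NBS at low temperature should stop at the monobromide.

Step 2
Reactants: 2 2-bromo-3,5-dimethoxyphenol
Product: 5 3,5-dimethoxy-2-(trimethylsilyl)phenyl trifluoromethanesulfonate, via silyl ether 3 (not isolated), via lithium silylphenolate 4 (not isolated)
Conditions: HMDS (1.5 equiv), THF, reflux, then evaporate; n-BuLi (1.1 equiv), THF, −100 → −78 °C; Tf2O (1.2 equiv), −100 °C → rt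
Reagents that add atoms: hexamethyldisilazane, C[Si](C)(C)N[Si](C)(C)C; trifluoromethanesulfonic anhydride, O=S(=O)(OS(=O)(=O)C(F)(F)F)C(F)(F)F
Why: O-silylation, bromine–lithium exchange and retro-Brook rearrangement (anionic 1,3-shift of silicon from oxygen to the lithiated carbon) should place the silyl group on C2 and free phenolate 4, which Tf2O traps in the same flask, the standard entry to ortho-silylaryl triflates as fluoride-triggered aryne precursors.

Step 3
Reactants: 6 5-ethynyl-1,2,3-trimethoxybenzene
Product: 9 3-(3,4,5-trimethoxyphenyl)prop-2-ynoic acid, via lithium acetylide 7 (not isolated), via lithium carboxylate 8 (not isolated)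
Conditions: n-BuLi (1.05 equiv), THF, −78 °C; CO2 (dry gas), −78 °C → rt; 1 M HCl
Reagents that add atoms: carbon dioxide, O=C=O
Why: Deprotonation of the terminal alkyne and carboxylation of the lithium acetylide is the standard preparation of arylpropiolic acids, and the three methoxy groups are inert to it.

Step 4
Reactants: 5 3,5-dimethoxy-2-(trimethylsilyl)phenyl trifluoromethanesulfonate; 9 3-(3,4,5-trimethoxyphenyl)prop-2-ynoic acid
Product: 12 5,7-dimethoxy-2-(3,4,5-trimethoxyphenyl)-4H-chromen-4-one, via 3,5-dimethoxybenzyne 10 (not isolated), via cesium ynone phenolate 11 (not isolated)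
Conditions: 5 (1.5 equiv), CsF (4 equiv), THF, 125 °C (sealed tube), 24 h
Reagents that add atoms: none
Why: Fluoride takes the silyl group of 5, triflate leaves and aryne 10 forms; the cesium carboxylate of 9 adds through oxygen to the aryne carbon that becomes C8a, the carbanion left on C4a attacks the ester carbonyl through a four-membered transition state and the acyl group moves from oxygen to carbon to give phenolate 11, whose oxygen then adds to the ynone before C3 is protonated. The closest known reaction type is the fluoride-induced formal insertion of arynes into the C–O bond of carboxylic acids to give ortho-hydroxyaryl ketones, which with arylpropiolic acids runs on to flavones. Ring C is the only ring closed, by 6-endo-dig oxa-Michael attack of the phenolate oxygen (O1) on the alkyne carbon that bears ring B (C2), the mode expected over 5-exo closure for such phenolates in an aprotic medium. No stereocentre is formed. The selectivity needed is the orientation of addition to the unsymmetrical aryne: the methoxy group on the carbon next to the triple bond makes the remote aryne carbon the more electrophilic one and stabilises by induction the carbanion that develops beside it, so oxygen should go to the remote carbon (C8a) and the acyl group to the carbon next to the methoxy group (C4a). Since the second methoxy group is meta to the first, this one orientation fixes the 5,7-dioxygenation pattern, and the high temperature should favour the acyl shift over simple protonation of the aryl anion.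

Step 5
Reactants: 12 5,7-dimethoxy-2-(3,4,5-trimethoxyphenyl)-4H-chromen-4-one
Product: 14 corymbosin (5-hydroxy-7-methoxy-2-(3,4,5-trimethoxyphenyl)-4H-chromen-4-one), via dichloroboron chelate 13 (not isolated)
Conditions: BCl3 (1 M in CH2Cl2, 2.0 equiv), CH2Cl2, −78 → 0 °C; H2O, then 1 M HCl
Reagents that add atoms: none
Why: In this chelation-controlled Lewis acid ether cleavage BCl3 is held by the C4 carbonyl oxygen and the peri C5 oxygen in a six-membered chelate, chloride removes only that methyl group, and the 7-OMe and the three ring B methoxy groups, which have no carbonyl beside them, should survive at 0 °C before hydrolysis of 13 gives the hydrogen-bonded 5-OH.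

**Compound list**
1 | 3,5-dimethoxyphenol | COc1cc(O)cc(OC)c1 | starting material
2 | 2-bromo-3,5-dimethoxyphenol | COc1cc(O)c(Br)c(OC)c1 | intermediate
3 | (2-bromo-3,5-dimethoxyphenoxy)trimethylsilane | COc1cc(O[Si](C)(C)C)c(Br)c(OC)c1 | intermediate
4 | lithium 3,5-dimethoxy-2-(trimethylsilyl)phenolate | COc1cc([O-])c([Si](C)(C)C)c(OC)c1.[Li+] | intermediate
5 | 3,5-dimethoxy-2-(trimethylsilyl)phenyl trifluoromethanesulfonate | COc1cc(OS(=O)(=O)C(F)(F)F)c([Si](C)(C)C)c(OC)c1 | intermediate
6 | 5-ethynyl-1,2,3-trimethoxybenzene | C#Cc1cc(OC)c(OC)c(OC)c1 | starting material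
7 | lithium (3,4,5-trimethoxyphenyl)acetylide | [Li]C#Cc1cc(OC)c(OC)c(OC)c1 | intermediate
8 | lithium 3-(3,4,5-trimethoxyphenyl)prop-2-ynoate | COc1cc(C#CC(=O)[O-])cc(OC)c1OC.[Li+] | intermediate
9 | 3-(3,4,5-trimethoxyphenyl)prop-2-ynoic acid | COc1cc(C#CC(=O)O)cc(OC)c1OC | intermediate
10 | 3,5-dimethoxybenzyne (1,2-didehydro-3,5-dimethoxybenzene) | COC1=CC(OC)=CC#C1 | intermediate
11 | cesium 3,5-dimethoxy-2-[3-(3,4,5-trimethoxyphenyl)prop-2-ynoyl]phenolate | COc1cc([O-])c(C(=O)C#Cc2cc(OC)c(OC)c(OC)c2)c(OC)c1.[Cs+] | intermediate
12 | 5,7-dimethoxy-2-(3,4,5-trimethoxyphenyl)-4H-chromen-4-one | COc1cc(OC)c2c(=O)cc(-c3cc(OC)c(OC)c(OC)c3)oc2c1 | intermediate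
13 | 5-(dichloroboranyloxy)-7-methoxy-2-(3,4,5-trimethoxyphenyl)-4H-chromen-4-one (boron chelated to the C4 carbonyl) | COc1cc(OB(Cl)Cl)c2c(=O)cc(-c3cc(OC)c(OC)c(OC)c3)oc2c1 | intermediate
14 | corymbosin, 5-hydroxy-7-methoxy-2-(3,4,5-trimethoxyphenyl)-4H-chromen-4-one | COc1cc(O)c2c(=O)cc(-c3cc(OC)c(OC)c(OC)c3)oc2c1 | target

**Step count and risks**
Total steps: 5. Longest linear sequence: 4 (steps 1, 2, 4, 5); step 3 supplies the second fragment.

Steps most likely to fail:

Step 4 (key step). The aryl anion may be protonated before the acyl shift, so that the acid is only O-arylated; the cesium arylpropiolate may lose CO2 at 125 °C; or the phenolate may close in the 5-exo mode. The fallback replaces the aryne by a stepwise ionic acylation and sets out from 6 and 2. The lithium acetylide 7 would be quenched with N-methoxy-N-methylcarbamoyl chloride to give N-methoxy-N-methyl-3-(3,4,5-trimethoxyphenyl)prop-2-ynamide F1. Bromophenol 2 would be lithiated twice (n-BuLi, 1 equiv, at O–H; then t-BuLi, 2 equiv, bromine–lithium exchange, THF, −78 °C) and added to F1 (Weinreb ketone synthesis). Work-up would give 1-(2-hydroxy-4,6-dimethoxyphenyl)-3-(3,4,5-trimethoxyphenyl)prop-2-yn-1-one F2, which K2CO3 in acetone at reflux should close 6-endo-dig to 12, where the route is rejoined.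

Step 1. Bromine may enter at C4 (para to OH) or twice. The fallback uses directed ortho-metalation in place of electrophilic substitution, sets out from 1 and also replaces step 2. Isopropyl isocyanate with catalytic Et3N would give 3,5-dimethoxyphenyl N-(propan-2-yl)carbamate F3. In situ N-silylation (TBSOTf, TMEDA), ortho-lithiation with n-BuLi/TMEDA at −78 °C between the carbamate and a methoxy group, TMSCl and acidic work-up would give 3,5-dimethoxy-2-(trimethylsilyl)phenyl N-(propan-2-yl)carbamate F4. DBU and Et2NH in MeCN would then cleave the carbamate and PhNTf2 would triflate the phenolate in the same flask, rejoining the route at 5.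

Step 5. The flanked central 4′-O-methyl group of ring B may be lost together with the 5-O-methyl group. The fallback, from 12, drives that double cleavage on purpose and then re-methylates selectively. Excess AlCl3 in CH2Cl2 at rt would remove both methyl groups, each through a chelate, giving 5-hydroxy-2-(4-hydroxy-3,5-dimethoxyphenyl)-7-methoxy-4H-chromen-4-one F5. MeI (1.05 equiv) and K2CO3 in acetone at rt should then methylate only the free 4′-OH, the 5-OH being held in a hydrogen bond to the C4 carbonyl, and so give 14.

**Further compounds**
F1 | step 4 | N-methoxy-N-methyl-3-(3,4,5-trimethoxyphenyl)prop-2-ynamide | CON(C)C(=O)C#Cc1cc(OC)c(OC)c(OC)c1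
F2 | step 4 | 1-(2-hydroxy-4,6-dimethoxyphenyl)-3-(3,4,5-trimethoxyphenyl)prop-2-yn-1-one | COc1cc(O)c(C(=O)C#Cc2cc(OC)c(OC)c(OC)c2)c(OC)c1
F3 | step 1 | 3,5-dimethoxyphenyl N-(propan-2-yl)carbamate | COc1cc(OC)cc(OC(=O)NC(C)C)c1
F4 | step 1 | 3,5-dimethoxy-2-(trimethylsilyl)phenyl N-(propan-2-yl)carbamate | COc1cc(OC(=O)NC(C)C)c([Si](C)(C)C)c(OC)c1
F5 | step 5 | 5-hydroxy-2-(4-hydroxy-3,5-dimethoxyphenyl)-7-methoxy-4H-chromen-4-one | COc1cc(O)c2c(=O)cc(-c3cc(OC)c(O)c(OC)c3)oc2c1
A1 | direct plan | 1-(2,6-dihydroxy-4-methoxyphenyl)ethan-1-one | CC(=O)c1c(O)cc(OC)cc1O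
A2 | direct plan | 5-hydroxy-7-methoxy-4H-chromen-4-one | COc1cc(O)c2c(=O)ccoc2c1
A3 | direct plan | [5-(chloromagnesiooxy)-7-methoxy-4-oxo-4H-chromen-2-yl]zinc chloride | COc1cc(O[Mg]Cl)c2c(=O)cc([Zn]Cl)oc2c1
A4 | direct plan | 5-iodo-1,2,3-trimethoxybenzene | COc1cc(I)cc(OC)c1OC
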